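Compound numbers are those of the steps and of the list after them: ring A series 1–10, ring B series 11–18, key step 19–21, endgame 22–24.

## Analysis of the target

Compound 24 is a (3R)-isoflavan: a chroman (ring A fused to the pyran ring O1–C2–C3–C4–C4a–C8a) that carries ring B on C3. Ring A is contiguously tetrasubstituted (C4a, C8a–O1, C8 with a 3-hydroxy-3-methylbutyl chain, C7–OH). Ring B is a 2',4'-dihydroxyphenyl group with a 1,1-dimethylallyl group on C5'. C3 is the only stereocentre; it has no neighbouring stereocentre or heteroatom to relay induction, so it must be set by a reagent or catalyst, and it becomes acidic whenever C2 is a carbonyl. The sensitive groups are three electron-rich phenols, a tertiary alcohol that acid would dehydrate or close onto O7 as a 2,2-dimethylchroman, and a 1,1-dimethylallyl group that acid would cyclise onto O4' and hydrogenation would saturate. The late steps therefore exclude acid, hydrogen and strong heating, which points to allyl ethers removed by zerovalent palladium as phenol protection. The difficulty is to join two heavily oxygenated arenes through a three-carbon bridge while creating the lone stereocentre and keeping every substituent in its place. The strategy rests on this: O1–C8a–C4a–C4 is a disguised ortho-quinone methide of ring A, and C3–C2 is the α-carbon and carbonyl of a ring B arylacetic acid, so C3 is an enolate carbon exactly where the two halves meet.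

## Retrosynthetic reasoning

**24 to 23.** The three phenolic O–H bonds are masked as allyl ethers. These survive fluoride, hydride and redox-condensation conditions, and their removal by zerovalent palladium with an amine acceptor is neutral. The C-bound 1,1-dimethylallyl group has no leaving group and is left alone.

**23 to 22.** The pyran is opened at O1–C2. Forward, the C8a phenol displaces the activated primary C2 hydroxyl in a Mitsunobu etherification. C3 is not a reacting centre and the tertiary alcohol cannot be activated, so the cut costs nothing in selectivity.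

**22 to 21.** C2 is raised to the lactone oxidation level. Forward, hydride reduction opens the lactone to phenol and primary alcohol. This also removes the only group that makes C3–H acidic, so it must follow the key step directly.

**21 to 10 and 18 (through 19 and 20).** The C3–C4 and C2–O1 bonds are cut together. This divides the molecule into two arenes of similar size, and both bonds form in one operation in the ring where they belong. C3 is created at the moment the halves are joined. The benzylic bromide 10 releases the ortho-quinone methide 19 on desilylation. The acyl imidazole 18 is turned by a chiral carbene into the azolium enolate 20. The forward step has to select one enolate face, keep 19 dilute and leave 21 unepimerised.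

**10 back to 6 (through 9, 8 and 7).** These are functional-group changes only: bromide from alcohol, alcohol from aldehyde, and a silyl ether and an allyl ether on the two phenols of 6. The phenols can be told apart because O2–H is hydrogen-bonded to the aldehyde and O4–H is not.

**6 to 5.** The C4a–C4 bond is cut by removing the formyl group. Compound 5 is symmetric, so ortho-formylation can give only one product. The forward method must be non-acidic because of the tertiary alcohol next to two phenols.

**5 to 2 and 3 (through 4).** The aryl–CH2 bond at C8 is cut. A B-alkyl Suzuki–Miyaura coupling brings in the whole side chain with its tertiary alcohol from the hydroboration product 4 of alkene 3. The iodide 2 comes from 1 by iodination between the hydroxyls, which fixes the 1,2,3-pattern from the start.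

**18 to 16 (through 17).** The acyl imidazole is made from the acid and the acid from its methyl ester. The ester protects the acid during the ring B chemistry.

**16 to 14 and 15.** The aryl–C(quaternary) bond at C5' is cut. A γ-selective allyl–aryl coupling of boronate 15 puts the 1,1-dimethylallyl group on the carbon that bromination selects. A thermal Claisen rearrangement is avoided here because the two allyl ethers would not survive it.

**14 back to 11 (through 13 and 12).** Bromination para to O2', allylation of both phenols and esterification lead back to the commercial acid 11.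

## Alternatives that were turned down

**Alternative 1:** C3–C4 is made inside a temporary five-membered ring. Ring A is attached as a benzyl ether to O2' of the ring B aryldiazoacetate A1. With a chiral dirhodium carboxylate such as Rh2(S-PTTL)4, the carbene inserts into the benzylic C–H bond next to that oxygen and gives the cis-dihydrobenzofuran ester A2. The benzylic C–O bond is later cleaved reductively, the ester becomes C2, and the pyran is closed on the C8a oxygen.
- For: the insertion is intramolecular through a five-membered transition state, and this reaction class is known for high enantio- and cis-selectivity. On enantiocontrol it is probably stronger than an intermolecular carbene-organocatalysed annulation. It also avoids a free quinone methide.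
- Against: the ring formed is not in the target and must be taken apart. The reductive C–O cleavage cannot use hydrogenolysis because of the 1,1-dimethylallyl group, and ionic or dissolving-metal variants threaten the tertiary alcohol and the alkene. A second stereocentre is made and then destroyed, and the cis ester can epimerise. A1 needs three kinds of protecting group and a diazo transfer, and the halves are joined early, so the sequence is long and linear.
- Comparison: the chosen route gives up some certainty in enantioselectivity. In return it forms both bonds directly in the pyran ring, is convergent and uses one protecting-group type for all phenols.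

**Alternative 2:** Ring A is built rather than bought. Irradiation of the diazomethyl enone A3, which already carries C2, C3, C4 and ring B, gives a vinylketene by Wolff rearrangement. This adds to the siloxyalkyne A4; cyclobutenone opening and 6π closure deliver the phenol A5, forming C8a–C8, C7–C6 and C8a–C4a.
- For: regiocontrol of the tetrasubstituted ring A is complete. The C8a phenol comes out free while O7 is silylated, a differentiation that the chosen route must earn by chelation in compounds 6 to 8. The silyl groups would come off with fluoride at the end, as mild as the palladium deallylation.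
- Against: the key step does nothing for C3, which needs a separate asymmetric step beforehand. A benzene ring that compound 1 supplies for nothing is constructed from two fragments that each take several steps. The photolysis generates a carbene in a molecule with an electron-rich arene and a terminal alkene, and the route is linear.
- Comparison: the chosen strategy sets C3 in the same step that joins the halves.

**Alternative 3:** O1–C8a is formed last on a dearomatised ring A. In the para-quinol A6 the C2 hydroxyl adds to the dienone β-carbon C8a, and acid-promoted loss of the C4a hydroxyl rearomatises to the 7-hydroxyisoflavan A7.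
- For: ring A comes from a simple para-substituted phenol, the two β-carbons are equivalent so ring closure has no regiochemical issue, and the 7-hydroxyl emerges unprotected. On the construction of O1 it is more direct than the chosen route.
- Against: A7 has no C8 side chain. Placing a 3-hydroxy-3-methylbutyl group afterwards between O1 and O7, in competition with the more open C6, is a hard regiochemical problem. The aromatisation needs acid with the 1,1-dimethylallyl group present, the oxidative dearomatisation must spare the electron-rich ring B, and C3 again comes from elsewhere.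
- Comparison: the chosen route carries the C8 chain from its first C–C bond (step 2) and never exposes late intermediates to acid.

Key step: step 14

## Route

Assumption: the (5aR,10bS) antipode of the triazolium catalyst is taken to expose the Re face of C3 in enolate 20; should a first run show the opposite sense, the (5aS,10bR) antipode is used with no other change.

**Step 1**
Reactants: 1 resorcinol
Product: 2 2-iodoresorcinol
Conditions: I2, NaHCO3, H2O, 0 °C → rt
Reagents that add atoms: iodine, II
Why: Electrophilic aromatic iodination of the resorcinolate in buffered water, a standard preparation in which attack occurs at C2 between the two hydroxyls.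

**Step 2**
Reactants: 2 2-iodoresorcinol; 3 2-methylbut-3-en-2-ol
Product: 5 2-(3-hydroxy-3-methylbutyl)benzene-1,3-diol, via alkylborane 4 (not isolated)
Conditions: 3, 9-BBN, THF, 0 °C → rt; then 2, Pd(OAc)2 (3 mol %), SPhos (6 mol %), aq. K3PO4, THF, 60 °C
Reagents that add atoms: none
Why: Anti-Markovnikov hydroboration of the terminal alkene (a slight excess of 9-BBN covers partial borinate formation at the hindered hydroxyl) followed by B-alkyl Suzuki–Miyaura coupling; the bulky electron-rich biarylphosphine 2-dicyclohexylphosphino-2',6'-dimethoxybiphenyl (SPhos) is suited to di-ortho-substituted halides and tolerates phenoxides.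

**Step 3**
Reactants: 5 2-(3-hydroxy-3-methylbutyl)benzene-1,3-diol
Product: 6 2,4-dihydroxy-3-(3-hydroxy-3-methylbutyl)benzaldehyde
Conditions: MgCl2, Et3N, (CH2O)n, MeCN, reflux
Reagents that add atoms: paraformaldehyde (as formaldehyde), C=O
Why: Magnesium phenoxide-directed ortho-formylation (Casnati–Skattebøl); the position between the hydroxyls is blocked and the two open ortho positions are equivalent, so one aldehyde should form, and the basic medium spares the tertiary alcohol.

**Step 4**
Reactants: 6 2,4-dihydroxy-3-(3-hydroxy-3-methylbutyl)benzaldehyde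
Product: 7 4-(allyloxy)-2-hydroxy-3-(3-hydroxy-3-methylbutyl)benzaldehyde
Conditions: allyl bromide (1.05 equiv), K2CO3, acetone, rt
Reagents that add atoms: allyl bromide, C=CCBr
Why: Williamson etherification; the 4-hydroxyl, para to the aldehyde, is the more acidic and is free, whereas the 2-hydroxyl is held in a hydrogen bond to the carbonyl, so monoallylation should occur at O4.

**Step 5**
Reactants: 7 4-(allyloxy)-2-hydroxy-3-(3-hydroxy-3-methylbutyl)benzaldehyde
Product: 8 4-(allyloxy)-2-[(tert-butyldimethylsilyl)oxy]-3-(3-hydroxy-3-methylbutyl)benzaldehyde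
Conditions: TBSCl, imidazole, DMAP (cat.), DMF, 40 °C
Reagents that add atoms: tert-butyldimethylsilyl chloride, C[Si](C)(Cl)C(C)(C)C
Why: Silylation of the remaining phenol; the tertiary alcohol is too hindered to react with the silyl chloride under these conditions.

**Step 6**
Reactants: 8 4-(allyloxy)-2-[(tert-butyldimethylsilyl)oxy]-3-(3-hydroxy-3-methylbutyl)benzaldehyde
Product: 9 4-[6-(allyloxy)-2-[(tert-butyldimethylsilyl)oxy]-3-(hydroxymethyl)phenyl]-2-methylbutan-2-ol
Conditions: NaBH4, MeOH–THF, −10 °C; aq. NH4Cl
Reagents that add atoms: none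
Why: Chemoselective borohydride reduction of the aldehyde; low temperature and a buffered quench limit migration of the silyl group from the phenolic to the benzylic oxygen.

**Step 7**
Reactants: 9 4-[6-(allyloxy)-2-[(tert-butyldimethylsilyl)oxy]-3-(hydroxymethyl)phenyl]-2-methylbutan-2-ol
Product: 10 4-[6-(allyloxy)-3-(bromomethyl)-2-[(tert-butyldimethylsilyl)oxy]phenyl]-2-methylbutan-2-ol
Conditions: CBr4, PPh3, CH2Cl2, 0 °C; filtered cold and used without chromatography
Reagents that add atoms: carbon tetrabromide, BrC(Br)(Br)Br
Why: Appel bromination; only the primary benzylic alkoxyphosphonium can be displaced by bromide, the tertiary alcohol is too hindered to be activated at 0 °C, and the neutral conditions keep the aryl silyl ether.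

**Step 8**
Reactants: 11 2,4-dihydroxyphenylacetic acid
Product: 12 methyl 2-(2,4-dihydroxyphenyl)acetate
Conditions: MeOH, H2SO4 (cat.), reflux
Reagents that add atoms: methanol, CO
Why: Fischer esterification; any benzofuranone formed by lactonisation onto the 2-hydroxyl is reopened by the large excess of methanol.

**Step 9**
Reactants: 12 methyl 2-(2,4-dihydroxyphenyl)acetate
Product: 13 methyl 2-[2,4-bis(allyloxy)phenyl]acetate
Conditions: allyl bromide (2.5 equiv), K2CO3, acetone, reflux
Reagents that add atoms: allyl bromide, C=CCBr
Why: Double Williamson etherification; carbonate is too weak to deprotonate the ester α-carbon, so only the oxygens are alkylated.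

**Step 10**
Reactants: 13 methyl 2-[2,4-bis(allyloxy)phenyl]acetate
Product: 14 methyl 2-[2,4-bis(allyloxy)-5-bromophenyl]acetate
Conditions: NBS, MeCN, 0 °C, dark
Reagents that add atoms: N-bromosuccinimide, O=C1CCC(=O)N1Br
Why: Electrophilic aromatic bromination para to O2' and ortho to O4'; C3' lies between two ethers and C6' is meta to both, and ionic bromination of the activated ring is faster than attack on the allyl alkenes.

**Step 11**
Reactants: 14 methyl 2-[2,4-bis(allyloxy)-5-bromophenyl]acetate; 15 prenylboronic acid pinacol ester
Product: 16 methyl 2-[2,4-bis(allyloxy)-5-(2-methylbut-3-en-2-yl)phenyl]acetate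
Conditions: 15, PdCl2(dtbpf) (3 mol %; dtbpf = 1,1'-bis(di-tert-butylphosphino)ferrocene), aq. K3PO4, THF, 40 °C
Reagents that add atoms: none
Why: γ-Selective Suzuki–Miyaura allyl–aryl coupling; transmetalation with allylic transposition places palladium on the tertiary carbon, and the bulky wide-bite-angle bisphosphine should drive reductive elimination before the allyl group isomerises, giving the 1,1-dimethylallyl arene. The mild temperature and the absence of a soft nucleophile should spare the aryl allyl ethers.

**Step 12**
Reactants: 16 methyl 2-[2,4-bis(allyloxy)-5-(2-methylbut-3-en-2-yl)phenyl]acetate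
Product: 17 2-[2,4-bis(allyloxy)-5-(2-methylbut-3-en-2-yl)phenyl]acetic acid
Conditions: LiOH, THF–H2O, rt; then 1 M HCl, 0 °C
Reagents that add atoms: lithium hydroxide, [Li+].[OH-]
Why: Ester saponification; allyl ethers and the 1,1-dimethylallyl group are inert to hydroxide and to the brief cold acidification.

**Step 13**
Reactants: 17 2-[2,4-bis(allyloxy)-5-(2-methylbut-3-en-2-yl)phenyl]acetic acid
Product: 18 2-[2,4-bis(allyloxy)-5-(2-methylbut-3-en-2-yl)phenyl]-1-(1H-imidazol-1-yl)ethan-1-one
Conditions: CDI, CH2Cl2, rt
Reagents that add atoms: 1,1'-carbonyldiimidazole, O=C(n1ccnc1)n1ccnc1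
Why: Acid activation with carbonyldiimidazole gives the acyl imidazole with loss of carbon dioxide and imidazole; no other group in 17 reacts.

**Step 14**
Reactants: 10 4-[6-(allyloxy)-3-(bromomethyl)-2-[(tert-butyldimethylsilyl)oxy]phenyl]-2-methylbutan-2-ol; 18 2-[2,4-bis(allyloxy)-5-(2-methylbut-3-en-2-yl)phenyl]-1-(1H-imidazol-1-yl)ethan-1-one
Product: 21 (3R)-7-(allyloxy)-3-[2,4-bis(allyloxy)-5-(2-methylbut-3-en-2-yl)phenyl]-8-(3-hydroxy-3-methylbutyl)chroman-2-one, via ortho-quinone methide 19 (not isolated), via azolium enolate 20 (not isolated)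
Conditions: (5aR,10bS)-2-mesityl-5a,10b-dihydro-4H,6H-indeno[2,1-b][1,2,4]triazolo[4,3-d][1,4]oxazin-2-ium tetrafluoroborate (15 mol %), CsF, 18-crown-6, 4 Å MS, THF, −20 °C; 18 in 1.5 equiv
Reagents that add atoms: none
Why: Fluoride from CsF, solubilised by 18-crown-6, removes the silyl group of 10 and the phenoxide expels bromide to give ortho-quinone methide 19, while the carbene formed from the triazolium salt adds to 18, displaces imidazolide and after α-deprotonation forms the (Z)-azolium enolate 20. The enolate carbon C3 adds to the methide carbon C4 in a conjugate addition that rearomatises ring A (C3–C4 bond), and the freed C8a phenoxide attacks the acyl azolium carbonyl in a 6-exo-trig lactonisation (C2–O1 bond) that closes the pyranone ring and releases the carbene; a concerted asynchronous oxa-Diels–Alder path would give the same product. The closest known reaction type is the carbene-catalysed enantioselective formal (4+2) annulation of fluoride-generated ortho-quinone methides with azolium enolates from arylacetyl imidazoles, which gives 3-substituted 3,4-dihydrocoumarins. C3 is the only new stereocentre and is controlled by the catalyst: the fused aminoindanol backbone blocks one face of the planar enolate so that C4 arrives on the Re face of C3, which corresponds to (R). The step needs enantioface selection, C–C bond formation ahead of O-acylation of the phenoxide, and capture of 19 faster than its dimerisation. Ring B acidifies the α-CH2 of 18 so that 20 forms readily, and its 2'-allyloxy group favours the (Z)-geometry; the O7 allyl ether, para to the methide carbon, eases formation of 19 and tempers its reactivity, and slow dissolution of CsF keeps its concentration low. Low temperature and a prompt neutral work-up protect the acidic C3–H of 21, which is taken directly into step 15.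

**Step 15**
Reactants: 21 (3R)-7-(allyloxy)-3-[2,4-bis(allyloxy)-5-(2-methylbut-3-en-2-yl)phenyl]-8-(3-hydroxy-3-methylbutyl)chroman-2-one
Product: 22 (2R)-2-[2,4-bis(allyloxy)-5-(2-methylbut-3-en-2-yl)phenyl]-3-[4-(allyloxy)-2-hydroxy-3-(3-hydroxy-3-methylbutyl)phenyl]propan-1-ol
Conditions: LiAlH4, THF, −20 → 0 °C; aq. potassium sodium tartrate
Reagents that add atoms: none
Why: Hydride reduction of the aryl ester lactone to phenol and primary alcohol; the activated lactone should be reduced faster than it is enolised, and once C2 is an alcohol C3 can no longer epimerise.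

**Step 16**
Reactants: 22 (2R)-2-[2,4-bis(allyloxy)-5-(2-methylbut-3-en-2-yl)phenyl]-3-[4-(allyloxy)-2-hydroxy-3-(3-hydroxy-3-methylbutyl)phenyl]propan-1-ol
Product: 23 4-[(3R)-7-(allyloxy)-3-[2,4-bis(allyloxy)-5-(2-methylbut-3-en-2-yl)phenyl]chroman-8-yl]-2-methylbutan-2-ol
Conditions: PPh3, DIAD, THF, 0 °C → rt
Reagents that add atoms: none
Why: Intramolecular Mitsunobu etherification; the phenol is the only acidic pronucleophile, the primary alcohol is activated and displaced in a 6-exo-tet closure, and the tertiary alcohol cannot form a reactive oxyphosphonium. C3 is not a reacting centre and keeps its configuration.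

**Step 17**
Reactants: 23 4-[(3R)-7-(allyloxy)-3-[2,4-bis(allyloxy)-5-(2-methylbut-3-en-2-yl)phenyl]chroman-8-yl]-2-methylbutan-2-ol
Product: 24 4-[(3R)-7-hydroxy-8-(3-hydroxy-3-methylbutyl)chroman-3-yl]-6-(2-methylbut-3-en-2-yl)benzene-1,3-diol
Conditions: Pd(PPh3)4 (10 mol %), morpholine, THF, rt, degassed
Reagents that add atoms: none
Why: Tsuji–Trost deallylation; zerovalent palladium ionises the three aryl allyl ethers and morpholine traps the allyl groups, while the C-bound 1,1-dimethylallyl group has no leaving group and the conditions are neutral.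

## Compound list

1 | resorcinol (benzene-1,3-diol) | Oc1cccc(O)c1 | starting material
2 | 2-iodoresorcinol (2-iodobenzene-1,3-diol) | Oc1cccc(O)c1I | intermediate
3 | 2-methylbut-3-en-2-ol | C=CC(C)(C)O | starting material
4 | 9-(3-hydroxy-3-methylbutyl)-9-borabicyclo[3.3.1]nonane | CC(C)(O)CCB1C2CCCC1CCC2 | intermediate (not isolated)
5 | 2-(3-hydroxy-3-methylbutyl)benzene-1,3-diol | CC(C)(O)CCc1c(O)cccc1O | intermediate
6 | 2,4-dihydroxy-3-(3-hydroxy-3-methylbutyl)benzaldehyde | CC(C)(O)CCc1c(O)ccc(C=O)c1O | intermediate
7 | 4-(allyloxy)-2-hydroxy-3-(3-hydroxy-3-methylbutyl)benzaldehyde | C=CCOc1ccc(C=O)c(O)c1CCC(C)(C)O | intermediate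
8 | 4-(allyloxy)-2-[(tert-butyldimethylsilyl)oxy]-3-(3-hydroxy-3-methylbutyl)benzaldehyde | C=CCOc1ccc(C=O)c(O[Si](C)(C)C(C)(C)C)c1CCC(C)(C)O | intermediate
9 | 4-[6-(allyloxy)-2-[(tert-butyldimethylsilyl)oxy]-3-(hydroxymethyl)phenyl]-2-methylbutan-2-ol | C=CCOc1ccc(CO)c(O[Si](C)(C)C(C)(C)C)c1CCC(C)(C)O | intermediate
10 | 4-[6-(allyloxy)-3-(bromomethyl)-2-[(tert-butyldimethylsilyl)oxy]phenyl]-2-methylbutan-2-ol | C=CCOc1ccc(CBr)c(O[Si](C)(C)C(C)(C)C)c1CCC(C)(C)O | intermediate
11 | 2,4-dihydroxyphenylacetic acid | OC(=O)Cc1ccc(O)cc1O | starting material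
12 | methyl 2-(2,4-dihydroxyphenyl)acetate | COC(=O)Cc1ccc(O)cc1O | intermediate
13 | methyl 2-[2,4-bis(allyloxy)phenyl]acetate | COC(=O)Cc1ccc(OCC=C)cc1OCC=C | intermediate
14 | methyl 2-[2,4-bis(allyloxy)-5-bromophenyl]acetate | COC(=O)Cc1cc(Br)c(OCC=C)cc1OCC=C | intermediate
15 | 4,4,5,5-tetramethyl-2-(3-methylbut-2-en-1-yl)-1,3,2-dioxaborolane (prenylboronic acid pinacol ester) | CC(C)=CCB1OC(C)(C)C(C)(C)O1 | starting material
16 | methyl 2-[2,4-bis(allyloxy)-5-(2-methylbut-3-en-2-yl)phenyl]acetate | COC(=O)Cc1cc(C(C)(C)C=C)c(OCC=C)cc1OCC=C | intermediate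
17 | 2-[2,4-bis(allyloxy)-5-(2-methylbut-3-en-2-yl)phenyl]acetic acid | OC(=O)Cc1cc(C(C)(C)C=C)c(OCC=C)cc1OCC=C | intermediate
18 | 2-[2,4-bis(allyloxy)-5-(2-methylbut-3-en-2-yl)phenyl]-1-(1H-imidazol-1-yl)ethan-1-one | C=CC(C)(C)c1cc(CC(=O)n2ccnc2)c(OCC=C)cc1OCC=C | intermediate
19 | 3-(allyloxy)-2-(3-hydroxy-3-methylbutyl)-6-methylidenecyclohexa-2,4-dien-1-one (ortho-quinone methide of ring A) | C=C1C=CC(OCC=C)=C(CCC(C)(C)O)C1=O | intermediate (not isolated)
20 | (Z)-2-[2,4-bis(allyloxy)-5-(2-methylbut-3-en-2-yl)phenyl]-1-[(5aR,10bS)-2-mesityl-5a,10b-dihydro-4H,6H-indeno[2,1-b][1,2,4]triazolo[4,3-d][1,4]oxazin-2-ium-1-yl]ethen-1-olate (azolium enolate) | [O-]/C(=C\c1cc(C(C)(C)C=C)c(OCC=C)cc1OCC=C)c1n2[C@H]3c4ccccc4C[C@H]3OCc2n[n+]1-c1c(C)cc(C)cc1C | intermediate (not isolated)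
21 | (3R)-7-(allyloxy)-3-[2,4-bis(allyloxy)-5-(2-methylbut-3-en-2-yl)phenyl]-8-(3-hydroxy-3-methylbutyl)chroman-2-one | C=CC(C)(C)c1cc([C@@H]2C(=O)Oc3c(ccc(OCC=C)c3CCC(C)(C)O)C2)c(OCC=C)cc1OCC=C | intermediate
22 | (2R)-2-[2,4-bis(allyloxy)-5-(2-methylbut-3-en-2-yl)phenyl]-3-[4-(allyloxy)-2-hydroxy-3-(3-hydroxy-3-methylbutyl)phenyl]propan-1-ol | C=CC(C)(C)c1cc([C@H](CO)Cc2ccc(OCC=C)c(CCC(C)(C)O)c2O)c(OCC=C)cc1OCC=C | intermediate
23 | 4-[(3R)-7-(allyloxy)-3-[2,4-bis(allyloxy)-5-(2-methylbut-3-en-2-yl)phenyl]chroman-8-yl]-2-methylbutan-2-ol | C=CC(C)(C)c1cc([C@@H]2COc3c(ccc(OCC=C)c3CCC(C)(C)O)C2)c(OCC=C)cc1OCC=C | intermediate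
24 | 4-[(3R)-7-hydroxy-8-(3-hydroxy-3-methylbutyl)chroman-3-yl]-6-(2-methylbut-3-en-2-yl)benzene-1,3-diol (CNP0420388.1) | C=CC(C)(C)c1cc([C@@H]2COc3c(ccc(O)c3CCC(C)(C)O)C2)c(O)cc1O | target

## Step count and least certain steps

Total: 17 steps. Longest linear sequence: 11 steps (steps 1–7 and 14–17, from resorcinol); the ring B branch is 6 steps (8–13) before the key step.

**Step 14 (key step).** The most likely failures are poor facial selectivity and loss of configuration. The electrophile is an unsubstituted methide carbon that gives the catalyst little to grip, and the product has an acidic C3–H in a basic fluoride medium. The quinone methide may also be consumed by dimerisation or by imidazolide or fluoride before the enolate reaches it.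
Fallback, setting out from 17 and 10 and returning at 22: acid 17 is coupled through its pivalic mixed anhydride (pivaloyl chloride, Et3N, LiCl) with (R)-4-benzyloxazolidin-2-one to the imide (R)-4-benzyl-3-{[2,4-bis(allyloxy)-5-(2-methylbut-3-en-2-yl)phenyl]acetyl}oxazolidin-2-one F1. Its sodium (Z)-enolate (NaN(SiMe3)2, THF, −78 °C) is alkylated by bromide 10 on the face away from the benzyl group, giving the (2R)-alkylated imide F2. LiBH4 (THF, trace water, 0 °C) cleaves the auxiliary to the silyl-protected primary alcohol F3, and n-Bu4NF in THF removes the silyl group to give 22.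

**Step 11.** Isomerisation of the allyl group on palladium before reductive elimination would give the linear prenyl arene, the more so next to an ortho-allyloxy group. Zerovalent palladium may also ionise the aryl allyl ethers.
Fallback, setting out from 12 and returning at 16: 12 is monoalkylated at the less hindered O4' with prenyl bromide (K2CO3, acetone) to methyl 2-[2-hydroxy-4-(3-methylbut-2-en-1-yloxy)phenyl]acetate F4, and the remaining phenol is silylated (TBSCl, imidazole) to the silyl ether F5. Aromatic Claisen rearrangement (N,N-diethylaniline, 180 °C, shortest possible time) should move the prenyl group with allylic inversion to C5', the bulky silyl ether and the tertiary terminus disfavouring C3', to give methyl 2-{2-[(tert-butyldimethylsilyl)oxy]-4-hydroxy-5-(2-methylbut-3-en-2-yl)phenyl}acetate F6. Allyl bromide with CsF in DMF then allylates both oxygens, the silyl ether being cleaved in the flask, and gives 16.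

**Step 2.** Oxidative addition and transmetalation at an iodide flanked by two phenoxides may be slow, so that β-hydride elimination of the alkylpalladium and protodeiodination take over.
Fallback, setting out from 2 and returning at 5: 2 is benzylated (benzyl bromide, K2CO3, DMF) to 1,3-bis(benzyloxy)-2-iodobenzene F7. A Heck reaction with methyl acrylate (Pd(OAc)2, n-Bu4NCl, NaHCO3, DMF, 90 °C) gives methyl (E)-3-[2,6-bis(benzyloxy)phenyl]prop-2-enoate F8. Hydrogenation over Pd/C saturates the alkene and removes both benzyl groups, giving methyl 3-(2,6-dihydroxyphenyl)propanoate F9, which may close to 5-hydroxychroman-2-one F10. Either form is converted by excess MeMgBr (THF, 0 °C) into 5.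

**Step 7.** The benzylic bromide is very electron-rich and may ionise on handling, leading to solvolysis, self-alkylation or loss of the silyl group on silica. Competing activation of the tertiary alcohol is a lesser concern.
Fallback, setting out from 8 and returning at 21: reductive amination of 8 with dimethylamine and NaBH(OAc)3 gives 4-[6-(allyloxy)-2-[(tert-butyldimethylsilyl)oxy]-3-[(dimethylamino)methyl]phenyl]-2-methylbutan-2-ol F11. Methyl iodide in acetonitrile gives the crystalline, storable benzyltrimethylammonium iodide F12. Under the conditions of step 14, fluoride removes the silyl group and the phenoxide expels trimethylamine, giving 19 and from it 21.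

## Further compounds

F1 | step 14 | (R)-4-benzyl-3-{[2,4-bis(allyloxy)-5-(2-methylbut-3-en-2-yl)phenyl]acetyl}oxazolidin-2-one | C=CC(C)(C)c1cc(CC(=O)N2[C@H](Cc3ccccc3)COC2=O)c(OCC=C)cc1OCC=C
F2 | step 14 | (R)-4-benzyl-3-{(2R)-3-[4-(allyloxy)-2-[(tert-butyldimethylsilyl)oxy]-3-(3-hydroxy-3-methylbutyl)phenyl]-2-[2,4-bis(allyloxy)-5-(2-methylbut-3-en-2-yl)phenyl]propanoyl}oxazolidin-2-one | C=CC(C)(C)c1cc([C@@H](Cc2ccc(OCC=C)c(CCC(C)(C)O)c2O[Si](C)(C)C(C)(C)C)C(=O)N2[C@H](Cc3ccccc3)COC2=O)c(OCC=C)cc1OCC=C
F3 | step 14 | (2R)-3-[4-(allyloxy)-2-[(tert-butyldimethylsilyl)oxy]-3-(3-hydroxy-3-methylbutyl)phenyl]-2-[2,4-bis(allyloxy)-5-(2-methylbut-3-en-2-yl)phenyl]propan-1-ol | C=CC(C)(C)c1cc([C@H](CO)Cc2ccc(OCC=C)c(CCC(C)(C)O)c2O[Si](C)(C)C(C)(C)C)c(OCC=C)cc1OCC=C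
F4 | step 11 | methyl 2-[2-hydroxy-4-(3-methylbut-2-en-1-yloxy)phenyl]acetate | COC(=O)Cc1ccc(OCC=C(C)C)cc1O
F5 | step 11 | methyl 2-{2-[(tert-butyldimethylsilyl)oxy]-4-(3-methylbut-2-en-1-yloxy)phenyl}acetate | COC(=O)Cc1ccc(OCC=C(C)C)cc1O[Si](C)(C)C(C)(C)C
F6 | step 11 | methyl 2-{2-[(tert-butyldimethylsilyl)oxy]-4-hydroxy-5-(2-methylbut-3-en-2-yl)phenyl}acetate | COC(=O)Cc1cc(C(C)(C)C=C)c(O)cc1O[Si](C)(C)C(C)(C)C
F7 | step 2 | 1,3-bis(benzyloxy)-2-iodobenzene | Ic1c(OCc2ccccc2)cccc1OCc1ccccc1
F8 | step 2 | methyl (E)-3-[2,6-bis(benzyloxy)phenyl]prop-2-enoate | COC(=O)/C=C/c1c(OCc2ccccc2)cccc1OCc1ccccc1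
F9 | step 2 | methyl 3-(2,6-dihydroxyphenyl)propanoate | COC(=O)CCc1c(O)cccc1O
F10 | step 2 | 5-hydroxychroman-2-one | O=C1CCc2c(O)cccc2O1
F11 | step 7 | 4-[6-(allyloxy)-2-[(tert-butyldimethylsilyl)oxy]-3-[(dimethylamino)methyl]phenyl]-2-methylbutan-2-ol | CN(C)Cc1ccc(OCC=C)c(CCC(C)(C)O)c1O[Si](C)(C)C(C)(C)C
F12 | step 7 | {4-(allyloxy)-2-[(tert-butyldimethylsilyl)oxy]-3-(3-hydroxy-3-methylbutyl)phenyl}methyl-trimethylammonium iodide | C[N+](C)(C)Cc1ccc(OCC=C)c(CCC(C)(C)O)c1O[Si](C)(C)C(C)(C)C.[I-]
A1 | alternative 1 | methyl 2-diazo-2-[4-(tert-butyldimethylsilyloxy)-5-(2-methylbut-3-en-2-yl)-2-{[4-(tert-butyldimethylsilyloxy)-2-(pivaloyloxy)-3-(3-methyl-3-(triethylsilyloxy)butyl)phenyl]methoxy}phenyl]acetate (ring B aryldiazoacetate with ring A benzyl ether) | COC(=O)C(=[N+]=[N-])c1cc(C(C)(C)C=C)c(O[Si](C)(C)C(C)(C)C)cc1OCc1ccc(O[Si](C)(C)C(C)(C)C)c(CCC(C)(C)O[Si](CC)(CC)CC)c1OC(=O)C(C)(C)C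
A2 | alternative 1 | methyl cis-2-aryl-2,3-dihydrobenzofuran-3-carboxylate (ring A aryl on C2, ring B fused, protected as in A1) | COC(=O)[C@@H]1[C@H](c2ccc(O[Si](C)(C)C(C)(C)C)c(CCC(C)(C)O[Si](CC)(CC)CC)c2OC(=O)C(C)(C)C)Oc2cc(O[Si](C)(C)C(C)(C)C)c(C(C)(C)C=C)cc21
A3 | alternative 2 | (E,6R)-1-diazo-6-[5-(2-methylbut-3-en-2-yl)-2,4-bis(triisopropylsilyloxy)phenyl]-7-(triethylsilyloxy)hept-3-en-2-one (diazomethyl enone) | [N-]=[N+]=CC(=O)/C=C/C[C@@H](CO[Si](CC)(CC)CC)c1cc(C(C)(C)C=C)c(O[Si](C(C)C)(C(C)C)C(C)C)cc1O[Si](C(C)C)(C(C)C)C(C)C
A4 | alternative 2 | triethyl{[2-methyl-6-(triisopropylsilyloxy)hex-5-yn-2-yl]oxy}silane (siloxyalkyne) | CC(C)[Si](OC#CCCC(C)(C)O[Si](CC)(CC)CC)(C(C)C)C(C)C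
A5 | alternative 2 | ring A phenol with open pyran chain: (R)-2-aryl-3-(2-hydroxyaryl)propyl triethylsilyl ether with O7, O2' and O4' as triisopropylsilyl ethers | C=CC(C)(C)c1cc([C@@H](Cc2ccc(O[Si](C(C)C)(C(C)C)C(C)C)c(CCC(C)(C)O[Si](CC)(CC)CC)c2O)CO[Si](CC)(CC)CC)c(O[Si](C(C)C)(C(C)C)C(C)C)cc1O[Si](C(C)C)(C(C)C)C(C)C
A6 | alternative 3 | 4-{(2R)-2-[2,4-bis(tert-butyldimethylsilyloxy)-5-(2-methylbut-3-en-2-yl)phenyl]-3-hydroxypropyl}-4-hydroxycyclohexa-2,5-dien-1-one (ring A para-quinol) | C=CC(C)(C)c1cc([C@H](CO)CC2(O)C=CC(=O)C=C2)c(O[Si](C)(C)C(C)(C)C)cc1O[Si](C)(C)C(C)(C)C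
A7 | alternative 3 | (3R)-3-[2,4-bis(tert-butyldimethylsilyloxy)-5-(2-methylbut-3-en-2-yl)phenyl]chroman-7-ol | C=CC(C)(C)c1cc([C@@H]2COc3cc(O)ccc3C2)c(O[Si](C)(C)C(C)(C)C)cc1O[Si](C)(C)C(C)(C)C
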